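Slowness at the head of a chain is where this flask begins: the electrophile has to leave the solid before anything can happen to it.

    acid set free + free base ⇌ salt of the base (K1 = 9100 L mol⁻¹, k1 = 0.62 L mol⁻¹ s⁻¹)
    electrophile + nucleophile → acid set free + target (k2 = 0.037 L mol⁻¹ s⁻¹)
    nucleophile + acid set free ⇌ protonated nucleophile, settled at all times (K3 = 58000 L mol⁻¹)
    target → over-reaction product (k4 = 7.2 × 10⁻⁵ s⁻¹)
    solid electrophile ⇌ electrophile, rate k5*(cs5 - [electrophile]) while solid is left; crystals form when [electrophile] > cs5 (cs5 = 3.8 mM, k5 = 1.2 × 10⁻⁴ s⁻¹)

in all of them: solid electrophile 10 mM; protonated nucleophile 18.0 mM (fed, over 1.0 h); time 5.0 h
- alder: free base 30.0 mM
- elm: free base 60.0 mM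
- birch: free base 120 mM

* part of the solid electrophile that has reacted (what has only dissolved counts as not reacted) at the end, alder
* part of the solid electrophile that has reacted (what has only dissolved counts as not reacted) at the end, elm
* part of the solid electrophile that has reacted (what has only dissolved counts as not reacted) at the end, birch
* what raising the concentration of free base from its lowest to its highest value here does to the part of the solid electrophile that has reacted (what has only dissolved counts as not reacted) (changes below 5 percentage points count as none) (no change / it rises / it falls)

While solid is left, [electrophile] should settle where dissolving balances its pseudo-first-order consumption. The dissolving coefficient times the gap below solubility then equals the rate constant of the target-forming step times [nucleophile] times [electrophile]. The part reacted is therefore roughly a ceiling, solubility times dissolving coefficient times the time after the feed, over the charge, multiplied by [nucleophile] / ([nucleophile] + crossover).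

Which numbers must be known well? The solubility enters as a plain factor and the charge as a plain divisor, so their errors pass whole. The dissolving coefficient stands in the ceiling and in the crossover, so part of its error cancels. The target-forming constant and [nucleophile] stand in the second factor, where an error is damped. The two balance constants reach the answer through [nucleophile], under a root. The step from target drops out, since over-reaction product counts as reacted.

Now the numbers. The ceiling rate is 1.64 mM h⁻¹, which gives 65.7% of the charge. The ratio of the two constants is 3.24 mM: the crossover, the [nucleophile] at which consumption per electrophile matches the dissolving coefficient. Taking both acid balances as held, and each nucleophile freed as leaving a salt, [nucleophile] squared in alder is about 0.157 times [protonated nucleophile] times [free base]. With the charges this gives 9.20 mM, and with that amount taken off both charges, 5.36 mM. That should stand on the high side, since the reaction adds acid. The reckoning for alder is 40.9%.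

The forecast gives 36% for alder, lower than this reckoning, then 41% for elm and 45% for birch, and of the part reacted as free base is raised it says: it rises, on the ground that “dissolution increasingly limits the rate”.

The simulation gives 32.7% for alder, below the reckoned value, 40.1% for elm and 46.6% for birch; from alder to birch it rises, by 14 percentage points. At the end of alder, [nucleophile] is 2.86 mM, under the crossover: consumption runs at 1.06 × 10⁻⁴ s⁻¹ against the dissolving coefficient 1.2 × 10⁻⁴ s⁻¹, and the balance gives 20.2% of the charge as electrophile, where alder holds 18.7%. At the end of birch, [nucleophile] is 5.92 mM, over the crossover, the balance gives 13.5%, and birch holds 12.8%.

All constants belong to no real substance; the result is computed.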